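**Strategy**

The route rests on a cut inside the saturated chain, at C7–C8 (C1 = carbinol carbon, C21 = CH2 on furan C2). The key step exploits the unbranched, stereocentre-free polymethylene run C1–C13 between the hydroxyl oxygen and the C14–C17 diyne: a copper-catalysed sp3–sp3 cross-coupling joins a C1–C7 Normant-type Grignard reagent, its hydroxyl masked only as the chloromagnesium alkoxide, to a C8–C21 primary bromide that already carries the diyne and the furan ring. One operation forms the C7–C8 bond, completes the C25 skeleton and, on work-up, delivers the free alcohol. The bromide arises from Cadiot–Chodkiewicz coupling of 2-(hex-5-ynyl)furan with 1,8-dibromooct-1-yne.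

Key step: step 6

Remark: the target has no stereocentre and no C=C bond, so no stereocontrol is needed anywhere in the route.

**Route**

Step 1
Reactants: 1 furan; 2 1-bromo-4-chlorobutane
Product: 4 2-(4-chlorobutyl)furan, via 2-furyllithium 3 (not isolated)
Conditions: furan (1.2 equiv), n-BuLi, THF, −78 → 0 °C; then 2, −78 °C → rt
Reagents that add atoms: n-butyllithium, CCCC[Li] (supplies only the lithium of intermediate 3; nothing of it remains in 4)
Why: Furan is lithiated at C2, its most acidic position next to the ring oxygen, and the 2-furyllithium should alkylate in an SN2 reaction at the C–Br end of the bromochloride much faster than at C–Cl, leaving the chloride for the next step.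

Step 2
Reactants: 4 2-(4-chlorobutyl)furan
Product: 5 2-(hex-5-yn-1-yl)furan
Conditions: LiC≡CH·H2NCH2CH2NH2 (1.5 equiv), NaI (cat.), DMSO, 0 °C → rt
Reagents that add atoms: lithium acetylide ethylenediamine complex, [Li]C#C.NCCN
Why: SN2 alkylation of lithium acetylide by a primary chloride in DMSO is the standard two-carbon homologation to a terminal alkyne, and the furan ring is inert to this basic, non-electrophilic medium.

Step 3
Reactants: 6 8-bromooct-1-yne
Product: 7 1,8-dibromooct-1-yne
Conditions: NBS (1.1 equiv), AgNO3 (10 mol%), acetone, rt, dark
Reagents that add atoms: N-bromosuccinimide, O=C1CCC(=O)N1Br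
Why: Silver-catalysed electrophilic bromination of the terminal alkyne C–H via the silver acetylide should give the 1-bromoalkyne without touching the primary alkyl bromide; the bromoalkyne is placed on this furan-free partner so that the furan never meets NBS.

Step 4
Reactants: 5 2-(hex-5-yn-1-yl)furan; 7 1,8-dibromooct-1-yne
Product: 8 2-(14-bromotetradeca-5,7-diyn-1-yl)furan
Conditions: CuCl (5 mol%), NH2OH·HCl, 30% aq n-BuNH2, Et2O, 0 °C, slow addition of 7, about 30 min
Reagents that add atoms: none
Why: Cadiot–Chodkiewicz heterocoupling, in which the copper(I) acetylide of 5 reacts with the sp C–Br bond of 7 to give the unsymmetrical 1,3-diyne; at 0 °C this coupling should be much faster than displacement of the primary sp3 C–Br by the amine.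

Step 5
Reactants: 9 7-chloroheptan-1-ol
Product: 11 [7-(chloromagnesiooxy)heptyl]magnesium chloride, via chloromagnesium 7-chloroheptan-1-olate 10 (not isolated)
Conditions: MeMgCl (1.0 equiv), THF, −10 °C → rt; then Mg turnings (I2-activated), THF, reflux; solution titrated and used as such
Reagents that add atoms: methylmagnesium chloride, C[Mg]Cl; magnesium, [Mg]
Why: Normant-type Grignard formation, in which MeMgCl first converts the alcohol into its chloromagnesium alkoxide and magnesium then inserts into the primary C–Cl bond, the alkoxide being inert toward the new C–Mg bond so that no protecting group is needed.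

Step 6
Reactants: 8 2-(14-bromotetradeca-5,7-diyn-1-yl)furan; 11 [7-(chloromagnesiooxy)heptyl]magnesium chloride
Product: 13 21-(furan-2-yl)henicosa-14,16-diyn-1-ol, via chloromagnesium alkoxide of the target 12 (not isolated)
Conditions: Li2CuCl4 (3 mol%), NMP (4 equiv), THF, −10 → 10 °C, slow addition of 11 (1.3 equiv); then sat. aq NH4Cl
Reagents that add atoms: none
Why: Transmetalation of the carbon-bound magnesium of 11 to catalytic copper gives an alkylcuprate that attacks the primary C–Br of 8 in an SN2-type oxidative addition, and reductive elimination from the copper(III) dialkyl forms the C7–C8 sp3–sp3 bond and returns copper(I). The closest known reaction type is the Kochi–Tamura (Li2CuCl4) coupling of Grignard reagents with primary alkyl halides in its NMP-accelerated form, run here with a Normant-type alkoxide-bearing Grignard reagent. No ring is closed and no stereocentre is formed. The step needs chemoselectivity for substitution at the sp3 C–Br over carbometalation of the C14–C17 diyne, over metalation of furan C5–H and over β-hydride elimination or homocoupling. This should be secured by the unhindered primary bromide, by catalytic copper with slow Grignard addition at or below 10 °C, and by the diyne being internal and dialkyl-substituted, so that it can only π-coordinate copper, an interaction known to stabilise the alkylcopper intermediates of such couplings. Aqueous NH4Cl then protonates alkoxide 12 to the free alcohol.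

**Compound list**

1 | furan | c1ccoc1 | starting material
2 | 1-bromo-4-chlorobutane | ClCCCCBr | starting material
3 | 2-furyllithium | [Li]c1ccco1 | intermediate
4 | 2-(4-chlorobutyl)furan | ClCCCCc1ccco1 | intermediate
5 | 2-(hex-5-yn-1-yl)furan | C#CCCCCc1ccco1 | intermediate
6 | 8-bromooct-1-yne | C#CCCCCCCBr | starting material
7 | 1,8-dibromooct-1-yne | BrC#CCCCCCCBr | intermediate
8 | 2-(14-bromotetradeca-5,7-diyn-1-yl)furan | BrCCCCCCC#CC#CCCCCc1ccco1 | intermediate
9 | 7-chloroheptan-1-ol | OCCCCCCCCl | starting material
10 | chloromagnesium 7-chloroheptan-1-olate | Cl[Mg]OCCCCCCCCl | intermediate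
11 | [7-(chloromagnesiooxy)heptyl]magnesium chloride | Cl[Mg]OCCCCCCC[Mg]Cl | intermediate
12 | chloromagnesium 21-(furan-2-yl)henicosa-14,16-diyn-1-olate | Cl[Mg]OCCCCCCCCCCCCCC#CC#CCCCCc1ccco1 | intermediate
13 | 21-(furan-2-yl)henicosa-14,16-diyn-1-ol | OCCCCCCCCCCCCCC#CC#CCCCCc1ccco1 | target

**Step count and risks**

Total step count: 6 (the preparation of the Grignard solution 11 counted as a step).
Longest linear sequence: 4 steps (steps 1, 2, 4, 6).

Steps most likely to fail:

1. Step 6. Carbometalation of the conjugated diyne by the alkylcopper or Grignard species, or homocoupling and reduction of the bromide, may compete with the cross-coupling. Fallback: the same C7–C8 bond is made by a B-alkyl Suzuki coupling. It sets out from bromide 8 and comes back at 13. Commercial hept-6-en-1-ol is silylated (TBSCl, imidazole, CH2Cl2) to tert-butyl(hept-6-en-1-yloxy)dimethylsilane F1. F1, in slight excess, is hydroborated with 9-BBN-H in THF to 9-[7-(tert-butyldimethylsilyloxy)heptyl]-9-borabicyclo[3.3.1]nonane F2. F2 and 8 are coupled with Pd(OAc)2/PCy3 and K3PO4·H2O in THF at rt to tert-butyl{[21-(furan-2-yl)henicosa-14,16-diyn-1-yl]oxy}dimethylsilane F3. TBAF in THF then cleaves the silyl ether to give 13.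

2. Step 4. Displacement of the primary alkyl bromide by the amine base and homocoupling of the bromoalkyne may erode the heterocoupling. Fallback: the C8 terminus is carried as a free alcohol and brominated only after the diyne is in place. It sets out from alkyne 5 and comes back at 8. Commercial oct-7-yn-1-ol is brominated (NBS, AgNO3, acetone) to 8-bromooct-7-yn-1-ol F4. Cadiot–Chodkiewicz coupling of F4 with 5 under the conditions of step 4 gives 14-(furan-2-yl)tetradeca-7,9-diyn-1-ol F5. An Appel reaction (CBr4, PPh3, CH2Cl2, 0 °C) converts F5 into 8.

3. Step 5. Magnesium insertion into the C–Cl bond may be sluggish in the presence of the poorly soluble alkoxide, with Wurtz coupling as a side process. Fallback: the hydroxyl is protected as an acetal and a conventional Grignard reagent is used. It sets out from 9 and comes back at 13. Reaction of 9 with 3,4-dihydro-2H-pyran (PPTS, CH2Cl2) gives racemic 2-[(7-chloroheptyl)oxy]oxane F6. Magnesium in refluxing THF converts F6 into {7-[(oxan-2-yl)oxy]heptyl}magnesium chloride F7. F7 is coupled with 8 under the Li2CuCl4 conditions of step 6 to 2-{[21-(furan-2-yl)henicosa-14,16-diyn-1-yl]oxy}oxane F8. PPTS in MeOH at rt then removes the acetal to give 13.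

**Further compounds**

F1 | step 6 | tert-butyl(hept-6-en-1-yloxy)dimethylsilane | C=CCCCCCO[Si](C)(C)C(C)(C)C
F2 | step 6 | 9-[7-(tert-butyldimethylsilyloxy)heptyl]-9-borabicyclo[3.3.1]nonane | CC(C)(C)[Si](C)(C)OCCCCCCCB1C2CCCC1CCC2
F3 | step 6 | tert-butyl{[21-(furan-2-yl)henicosa-14,16-diyn-1-yl]oxy}dimethylsilane | CC(C)(C)[Si](C)(C)OCCCCCCCCCCCCCC#CC#CCCCCc1ccco1
F4 | step 4 | 8-bromooct-7-yn-1-ol | OCCCCCCC#CBr
F5 | step 4 | 14-(furan-2-yl)tetradeca-7,9-diyn-1-ol | OCCCCCCC#CC#CCCCCc1ccco1
F6 | step 5 | 2-[(7-chloroheptyl)oxy]oxane (racemic) | ClCCCCCCCOC1CCCCO1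
F7 | step 5 | {7-[(oxan-2-yl)oxy]heptyl}magnesium chloride | Cl[Mg]CCCCCCCOC1CCCCO1
F8 | step 5 | 2-{[21-(furan-2-yl)henicosa-14,16-diyn-1-yl]oxy}oxane (racemic) | C1CCCC(O1)OCCCCCCCCCCCCCC#CC#CCCCCc1ccco1
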